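**Strategy.** The target is cut at the C12′ methine (labdane numbering; primed atoms belong to the butenolide half, fragment B), which joins C11′, the furanone α‑carbon C13′ and the ketone carbon C15 of the methyl‑ester half (fragment A). Both new bonds are made in one three‑component operation: a C12′ aldehyde condenses with tetronic acid at C13′ and the C15 nitronate of a fragment A nitroalkane adds to the resulting alkylidene. Tetronic acid thus acts as a butenolide C13′ anion and the nitro group as a masked C15 ketone. One andrographolide‑derived acetonide aldehyde supplies both decalins; no ring is closed.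

Key step: step 6

Assumption: the quinine‑derived amine–thiourea is taken to deliver the nitronate to the face of C12′ that gives the 12′S adduct; if a first trial shows the opposite sense, the quinidine‑derived pseudoenantiomer takes its place in the same protocol.

**Step 1**
Reactants: 1 andrographolide
Product: 2 andrographolide 3,19‑acetonide (C14–OH free)
Conditions: Me2C(OMe)2, PPTS (cat.), CH2Cl2, 40 °C
Reagents that add atoms: 2,2‑dimethoxypropane, COC(C)(C)OC
Why: Acid‑catalysed transacetalisation should tie the C3/C19 1,3‑diol into a six‑membered isopropylidene acetal, while the lone C14–OH cannot form a cyclic acetal and no stereocentre is touched.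

**Step 2**
Reactants: 2 andrographolide 3,19‑acetonide
Product: 3 C12 aldehyde acetonide (decalin C9–CH2–CHO)
Conditions: KMnO4, THF, 0 °C; filtration through Celite
Reagents that add atoms: KMnO4 (potassium permanganate), [K+].[O-][Mn](=O)(=O)=O
Why: Permanganate oxidative cleavage should start by cycloaddition to the electron‑poor conjugated C12=C13 bond of the alkylidene lactone rather than to the isolated C8=C17 methylene, and the manganate ester should fragment to the C12 aldehyde and a keto‑lactone without touching C9.

**Step 3**
Reactants: 3 C12 aldehyde acetonide (the portion destined for fragment A), 4 methyl acrylate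
Product: 5 Morita–Baylis–Hillman alcohol (C12 epimers)
Conditions: DABCO (1 equiv), methyl acrylate (5 equiv), 1,4‑dioxane/H2O 1:1, rt
Reagents that add atoms: none
Why: In this Morita–Baylis–Hillman reaction the DABCO–acrylate zwitterion adds to the C12 aldehyde and DABCO is then expelled; the new C12 carbinol centre forms unselectively, which is harmless because step 5 destroys it.

**Step 4**
Reactants: 5 Morita–Baylis–Hillman alcohol
Product: 6 Morita–Baylis–Hillman acetate (C12 epimers)
Conditions: Ac2O, Et3N, DMAP (cat.), CH2Cl2, 0 °C → rt
Reagents that add atoms: acetic anhydride, CC(=O)OC(C)=O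
Why: DMAP‑catalysed acylation of the secondary allylic alcohol should give the leaving group for the allylic substitution without affecting the acetonide.

**Step 5**
Reactants: 6 Morita–Baylis–Hillman acetate, 7 nitromethane
Product: 8 fragment A nitroalkane (12E)
Conditions: MeNO2 (20 equiv), K2CO3, DMF, 0 °C → rt
Reagents that add atoms: none
Why: SN2′ substitution (conjugate addition of the nitromethane anion to the acrylate CH2, then E1cB loss of acetate) should give the 12E enoate because elimination goes through the conformer that keeps C11 away from the ester (1,3‑allylic strain), and the excess of nitromethane should suppress a second allylation.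

**Step 6**
Reactants: 3 C12 aldehyde acetonide (fragment B aldehyde), 9 tetronic acid, 8 fragment A nitroalkane
Product: 11 C15‑nitro tetronic acid adduct (12′S; C15 epimers), via alkylidene tetronic acid 10 (not isolated)
Conditions: 8 (1.1 equiv), 9‑amino‑9‑deoxy‑epi‑quinine N′‑[3,5‑bis(trifluoromethyl)phenyl]thiourea (1.1 equiv, recovered), 4 Å MS, CH2Cl2, −20 °C; 3 (1.0 equiv, CH2Cl2) and 9 (1.0 equiv, THF) added from separate syringes over 6 h; then 0 °C; cold aq. citric acid work‑up
Reagents that add atoms: none
Why: Proposed new method: the quinuclidinium tetronate formed as 9 enters condenses with aldehyde 3 (aldol addition, loss of water to the sieves) to give the 3‑alkylidene furan‑2,4‑dione 10, and the amine released by that condensation deprotonates 8, so the thiourea‑bound C15 nitronate adds to C12′ of 10 held on the ammonium N–H and gives the tetronate of 11. The closest known reaction type is the three‑component Knoevenagel–Michael coupling of aldehydes, cyclic 1,3‑dicarbonyl compounds and carbon nucleophiles, together with amine–thiourea‑mediated additions of nitroalkanes to alkylidene malonates and alkylidene Meldrum's acids; a nitroalkane as third partner with tetronic acid is the untested part. No ring is closed, so no closure mode applies; the bonds formed are C12′–C13′ and C15–C12′. The C12′ configuration is set by the chiral amine–thiourea, which fixes the face of the alkylidene that meets the nitronate; the decalin stereocentres are expected to exert only a weak bias, and C15 forms as a mixture that step 9 erases. The step needs nitronate addition to 10 to win over tetronate addition to 10 and over Henry addition to 3: simultaneous slow addition keeps tetronate and aldehyde scarce while nitronate is available, and the 2:1 tetronic acid adduct and the Henry adduct are expected to be reversible reservoirs, whereas the nitro adduct should not revert. A full equivalent of the chiral base is used because both the reactant and the product tetronic acids are far stronger acids than 8 and would hold a substoichiometric amine as its salt.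

**Step 7**
Reactants: 11 C15‑nitro tetronic acid adduct
Product: 12 C14′ enol triflate (12′S; C15 epimers)
Conditions: iPr2NEt (1.2 equiv), Tf2O (1.1 equiv), CH2Cl2, −78 °C
Reagents that add atoms: trifluoromethanesulfonic anhydride, O=S(=O)(OS(=O)(=O)C(F)(F)F)C(F)(F)F
Why: O‑sulfonylation of the tetronate (a vinylogous carboxylate) at the C14′ oxygen should be selective because one equivalent of amine at −78 °C ionises only the tetronic acid and not the much weaker, kinetically slow nitroalkane acid.

**Step 8**
Reactants: 12 C14′ enol triflate
Product: 13 C15‑nitro butenolide (12′S; C15 epimers)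
Conditions: Pd(OAc)2 (5 mol %), PPh3 (10 mol %), HCO2H·Et3N (1:1, 2 equiv), DMF, 40 °C
Reagents that add atoms: none
Why: Palladium‑catalysed formate hydrogenolysis of a vinyl triflate (oxidative addition of zerovalent palladium into C14′–OTf, formate exchange, decarboxylation, C–H reductive elimination) should give the butenolide; the 1:1 ammonium formate keeps the medium close to neutral, so the nitroalkane is not ionised.

**Step 9**
Reactants: 13 C15‑nitro butenolide
Product: 15 C15 ketone bis‑acetonide (12′S), via sodium nitronate 14 (not isolated)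
Conditions: NaOMe (1.05 equiv), MeOH/THF, 0 °C; then aq. TiCl3, NH4OAc (pH 5–6), 0 °C → rt
Reagents that add atoms: water, O
Why: In this reductive Nef reaction trivalent titanium reduces the nitronate through the oxime to the imine, which hydrolyses at pH 5–6, so both C15 epimers converge on one ketone and the newly acidic C12′–H is never exposed to base.

**Step 10**
Reactants: 15 C15 ketone bis‑acetonide
Product: 16 CNP0330094.1
Conditions: AcOH/H2O 7:3, rt
Reagents that add atoms: none
Why: Mild acid hydrolysis of the two isopropylidene acetals should free the four hydroxyl groups without isomerising the exocyclic alkenes or enolising the C15 ketone towards C12′.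

**Compound list**
1 | andrographolide | C=C1CC[C@@H]2[C@](C)(CO)[C@H](O)CC[C@@]2(C)[C@@H]1C/C=C1/C(=O)OC[C@H]1O | starting material
2 | andrographolide 3,19‑acetonide (3,19‑O‑isopropylidene, C14–OH free) | C=C1CC[C@@H]2[C@](C)(COC3(C)C)[C@H](O3)CC[C@@]2(C)[C@@H]1C/C=C1/C(=O)OC[C@H]1O | intermediate
3 | C12 aldehyde acetonide: 3,19‑O‑isopropylidene‑13,14,15,16‑tetranorlabd‑8(17)‑en‑12‑al | O=CC[C@@H]1C(=C)CC[C@@H]2[C@](C)(COC3(C)C)[C@H](O3)CC[C@]21C | intermediate
4 | methyl acrylate | C=CC(=O)OC | starting material
5 | Morita–Baylis–Hillman alcohol: methyl 2‑methylene‑3‑hydroxy ester with the carbinol at C12 (C12 epimers) | C=C1CC[C@@H]2[C@](C)(COC3(C)C)[C@H](O3)CC[C@@]2(C)[C@@H]1CC(O)C(=C)C(=O)OC | intermediate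
6 | C12 acetate of 5 (C12 epimers) | C=C1CC[C@@H]2[C@](C)(COC3(C)C)[C@H](O3)CC[C@@]2(C)[C@@H]1CC(OC(C)=O)C(=C)C(=O)OC | intermediate
7 | nitromethane | C[N+](=O)[O-] | starting material
8 | fragment A nitroalkane: (12E)‑enoate, C13 bearing CO2Me and the C14H2–C15H2NO2 chain, 3,19‑acetonide | C=C1CC[C@@H]2[C@](C)(COC3(C)C)[C@H](O3)CC[C@@]2(C)[C@@H]1C/C=C(\CC[N+](=O)[O-])C(=O)OC | intermediate
9 | tetronic acid (furan‑2,4(3H,5H)‑dione) | O=C1CC(=O)CO1 | starting material
10 | alkylidene tetronic acid: 3‑alkylidene furan‑2,4‑dione from 3 (C12′=C13′, geometry undefined) | O=C1OCC(=O)C1=CC[C@@H]1C(=C)CC[C@@H]2[C@](C)(COC3(C)C)[C@H](O3)CC[C@]21C | intermediate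
11 | C15‑nitro tetronic acid adduct, bis‑acetonide: C15 bonded to C12′ (S), which carries C11′ and the 4‑hydroxy‑2(5H)‑furanon‑3‑yl group (C15 epimers) | C=C1CC[C@@H]2[C@](C)(COC3(C)C)[C@H](O3)CC[C@@]2(C)[C@@H]1C/C=C(\CC([N+](=O)[O-])[C@@H](C[C@@H]1C(=C)CC[C@@H]2[C@](C)(COC3(C)C)[C@H](O3)CC[C@]21C)C1=C(O)COC1=O)C(=O)OC | intermediate
12 | C14′ enol triflate of 11 (12′S; C15 epimers) | C=C1CC[C@@H]2[C@](C)(COC3(C)C)[C@H](O3)CC[C@@]2(C)[C@@H]1C/C=C(\CC([N+](=O)[O-])[C@@H](C[C@@H]1C(=C)CC[C@@H]2[C@](C)(COC3(C)C)[C@H](O3)CC[C@]21C)C1=C(OS(=O)(=O)C(F)(F)F)COC1=O)C(=O)OC | intermediate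
13 | C15‑nitro butenolide, bis‑acetonide (12′S; C15 epimers) | C=C1CC[C@@H]2[C@](C)(COC3(C)C)[C@H](O3)CC[C@@]2(C)[C@@H]1C/C=C(\CC([N+](=O)[O-])[C@@H](C[C@@H]1C(=C)CC[C@@H]2[C@](C)(COC3(C)C)[C@H](O3)CC[C@]21C)C1=CCOC1=O)C(=O)OC | intermediate
14 | sodium C15 nitronate of 13 | C=C1CC[C@@H]2[C@](C)(COC3(C)C)[C@H](O3)CC[C@@]2(C)[C@@H]1C/C=C(\CC(=[N+]([O-])[O-])[C@@H](C[C@@H]1C(=C)CC[C@@H]2[C@](C)(COC3(C)C)[C@H](O3)CC[C@]21C)C1=CCOC1=O)C(=O)OC.[Na+] | intermediate
15 | C15 ketone bis‑acetonide (12′S) | C=C1CC[C@@H]2[C@](C)(COC3(C)C)[C@H](O3)CC[C@@]2(C)[C@@H]1C/C=C(\CC(=O)[C@@H](C[C@@H]1C(=C)CC[C@@H]2[C@](C)(COC3(C)C)[C@H](O3)CC[C@]21C)C1=CCOC1=O)C(=O)OC | intermediate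
16 | CNP0330094.1: fragment A (12E)‑methyl ester joined through its C15 ketone to C12′ (S) of the fragment B butenolide, both halves with free C3/C19 diols | C=C1CC[C@@H]2[C@](C)(CO)[C@H](O)CC[C@@]2(C)[C@@H]1C/C=C(\CC(=O)[C@@H](C[C@@H]1C(=C)CC[C@@H]2[C@](C)(CO)[C@H](O)CC[C@]21C)C1=CCOC1=O)C(=O)OC | target

**Step count.** Total: 10 steps. Longest linear sequence: 10 steps (1 → 16 through the fragment A arm; the fragment B arm uses steps 1, 2 and 6–10).

**Steps most likely to fail**

Step 6. The alkylidene may be drained into the 2:1 tetronic acid adduct or the aldehyde into a Henry adduct faster than these revert, and facial selectivity at C12′ may be poor. The fallback makes the two bonds one after the other by known reactions. It sets out from 8 and 3: a base‑catalysed Henry reaction (tetramethylguanidine cat., THF, 0 °C) forms C15–C12′ and should give the β‑nitro alcohol F1. Mesylation–elimination (MsCl, Et3N, CH2Cl2, 0 °C) should give the (E)‑nitroalkene F2. The quinine‑ or quinidine‑derived amine–thiourea (10 mol %, the pseudoenantiomer that gives the 12′S adduct; CH2Cl2/THF, −20 °C) then mediates Michael addition of tetronic acid 9 to C12′ of F2, a standard 1,3‑dicarbonyl‑to‑nitroalkene addition in which the catalyst again sets C12′. The route is rejoined at 11.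

Step 2. Over‑oxidation of the aldehyde to the acid, or competing attack on the C8=C17 methylene, may erode the cleavage. The fallback sets out from 2: Weitz–Scheffer epoxidation (tBuOOH, DBU, CH2Cl2, 0 °C), which can only engage the electron‑poor C12=C13 bond, should give the 12,13‑epoxy lactone F3. H5IO6 (THF/H2O, 0 °C) then hydrolyses the epoxide and cleaves the resulting diol. Any acetonide lost is restored under the conditions of step 1. The route is rejoined at 3.

Step 9. Methoxide may open the butenolide before the hindered nitro group is ionised, reduction may stall at the oxime, or C12′ may epimerise once the ketone is present. The fallback sets out from 13 and avoids base altogether: the free nitro compound is treated with unbuffered aqueous TiCl3 in DME at rt, where reduction to the imine and its hydrolysis take place in acid. The aqueous HCl of the reagent should cleave both acetonides in the same flask, so the route is rejoined directly at 16. This fallback makes no new compound (F0).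

**Further compounds**
F1 | step 6 | β‑nitro alcohol from Henry addition of 8 to 3 (C15–NO2, C12′–OH; diastereomer mixture) | C=C1CC[C@@H]2[C@](C)(COC3(C)C)[C@H](O3)CC[C@@]2(C)[C@@H]1C/C=C(\CC([N+](=O)[O-])C(O)C[C@@H]1C(=C)CC[C@@H]2[C@](C)(COC3(C)C)[C@H](O3)CC[C@]21C)C(=O)OC
F2 | step 6 | (E)‑nitroalkene C12′=C15(NO2) from dehydration of F1 | C=C1CC[C@@H]2[C@](C)(COC3(C)C)[C@H](O3)CC[C@@]2(C)[C@@H]1C/C=C(\C/C(=C\C[C@@H]1C(=C)CC[C@@H]2[C@](C)(COC3(C)C)[C@H](O3)CC[C@]21C)[N+](=O)[O-])C(=O)OC
F3 | step 2 | 12,13‑epoxide of andrographolide 3,19‑acetonide (epoxide epimers) | C=C1CC[C@@H]2[C@](C)(COC3(C)C)[C@H](O3)CC[C@@]2(C)[C@@H]1CC1OC12C(=O)OC[C@H]2O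
F0 | step 9 | none | none
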